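**Assumption:** The target SMILES has no stereocentre, and the C5–C2′ aryl–benzofuran axis is not configurationally stable (the benzofuran presents only O1′ and C3′–H to it). The compound is therefore achiral, no enantiocontrol is needed, and racemic intermediates are acceptable. Compounds 1, 2, 7 and 11 are taken as commercial.

## Analysis of the target

Cathafuran C is a 2,2-dimethyl-2H-chromene (O1, C2–C4, C4a–C8a) whose benzo ring carries a 6-hydroxy-1-benzofuran-2-yl group at C5, a prenyl group at C6 and a free hydroxyl at C7. The benzo ring is thus a pentasubstituted resorcinol: oxygens at C7 and C8a (meta), the only ring hydrogen at C8 between them, and three contiguous carbon substituents at C4a (pyran C4), C5 (benzofuran C2′) and C6 (prenyl). There is no stereocentre, and the C5–C2′ axis rotates freely. The sensitive groups are the chromene C3=C4 bond and the prenyl alkene, both acid-labile (the prenyl closes onto the C7 hydroxyl to a chromane), and two electron-rich phenols plus the benzofuran, which are oxidisable. The substitution pattern runs against arene reactivity: the benzofuranyl group sits meta to both oxygens, the two C5 units occupy the hindered positions beside it, and the open position C8 is the most nucleophilic one. In addition, the two oxygen/C5 pairs (O7 with the C6 prenyl, O8a with C4a) are constitutionally alike, yet only one is closed to the pyran. The feature the route exploits is that this ring is exactly what forms when an alkoxyacetylene (C7, C8) is inserted into a cyclobutenone (C8a, C4a, C5, C6): the ketene-derived oxygen emerges as a free hydroxyl at C8a and the alkyne-derived one as an ether at C7, which differentiates the two pairs.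

## Retrosynthetic reasoning

**22 from 21.** The two phenols are unveiled last from the bis(methyl ether) 21 by nucleophilic O-demethylation. The only bonds cut are the two O–CH3 bonds. The tertiary pyran ether cannot react by SN2, so nothing else in the molecule is at risk from the mode of cleavage itself.

**21 from 18.** The pyran ring is cut at O1–C2, and the C3=C4 unsaturation is removed. The precursor is phenol 18, which carries two identical prenyl groups, one beside a free hydroxyl and one beside a methoxy group. Only the prenyl next to the free hydroxyl can be closed by an oxygen-directed cyclofunctionalisation followed by elimination, so the regiochemistry of the chromene is decided by which oxygen is free.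

**18 from 10 and 13 (key disconnection).** The benzo ring is cut at C8–C8a and C6–C7. C7 and C8 with the methoxy group come from methoxyethyne 13. C8a, C4a, C5 and C6 with all three carbon substituents come from cyclobutenone 10. This cut is chosen because C8 is the only CH of the ring and maps onto the terminal alkyne carbon, and because the meta dioxygen pattern is what the ketene/ynol ether benzannulation produces. It delivers the free hydroxyl next to one prenyl and the ether next to the other. The forward reaction must open the strained ring, capture the vinylketene with 13 in the right orientation, and aromatise.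

**10 from 6 and 7.** The C5–C2′ bond is cut. Lithiated 6-methoxybenzofuran 7 adds to the carbonyl of the vinylogous ester 6, and acid transposes the carbonyl. The ethoxy group of 6 serves only as a leaving group.

**6 from 4.** The cyclobutenone is cut into two molecules of the same ynol ether 4. One loses ethene to become prenylketene 5, the other acts as ketenophile. The equal prenyl groups at C2 and C4 of 6 therefore come from one building block.

**4 from 1 and 2; 13 from 11.** Ynol ether 4 is the prenylation product of ethoxyethyne 1 with prenyl bromide 2. Methoxyethyne 13 is made by elimination from chloroacetal 11.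

## Alternatives that were turned down

**Alternative 1:** The textbook route cuts the benzofuran O1′–C2′ and C3′–C3a′ bonds. A palladium/copper alkynylation of an ortho-iodophenol with a 3,5-dimethoxyphenylacetylene and cycloisomerisation would give the trimethyl ether A1, and demethylation the triphenol A2 (moracin M). Two C-prenylations and an oxidative closure of one arm would follow. It was turned down because both C5 units must enter ortho to the benzofuranyl group, the most hindered positions. Electrophiles and directed metalation prefer the carbon between the two oxygens and the electron-rich benzofuran ring. The three phenols of A2 are not differentiated, so the single pyran closure has no control element. The step economy of the benzofuran synthesis is lost in the end game.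

**Alternative 2:** The biaryl bond C5–C2′ is cut, and the forward key step is a Suzuki–Miyaura coupling of a 2-benzofuranylboron reagent with the fully substituted bromochromene A3. It was turned down because it only moves the problem into A3. Its bromine sits meta to both oxygens between two carbon substituents, where bromination does not go (C8 reacts instead). Building A3 would need the same regiochemical solution as the target. The coupling itself would join a di-ortho-substituted bromide with a 2-heteroarylboron species that is prone to protodeboronation.

**Alternative 3:** The benzo ring is derived from a carbocycle: 5-aryl-cyclohexane-1,3-dione A4, α′-alkylation of its vinylogous ester to A5 (Stork–Danheiser type), a second arm, then dehydrogenation to the resorcinol. It was turned down because the dione reacts with enals and alkyl halides at the carbon between the carbonyls, which corresponds to C8, the one position that must stay unsubstituted. Each vinylogous ester allows alkylation on one side only, so the second arm needs a carbonyl transposition. The final aromatisation needs an oxidant in the presence of two prenyl alkenes and an electron-rich benzofuran. The sequence is long and oxidatively fragile.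

Key step: step 5

## Route

**Step 1**
Reactants: 1 ethoxyethyne (ethoxyacetylene); 2 1-bromo-3-methylbut-2-ene (prenyl bromide)
Product: 4 1-ethoxy-5-methylhex-4-en-1-yne, via lithium ethoxyacetylide 3 (not isolated)
Conditions: n-BuLi, THF, −78 °C; then 2, HMPA, −78 → 0 °C
Reagents that add atoms: none
Why: C-alkylation of a lithium alkoxyacetylide; SN2 at the primary allylic carbon is favoured over SN2′ because the γ-terminus of 2 is disubstituted, and HMPA raises the nucleophilicity of the acetylide.

**Step 2**
Reactants: 4 1-ethoxy-5-methylhex-4-en-1-yne (two molecules)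
Product: 6 rac-3-ethoxy-2,4-bis(3-methylbut-2-en-1-yl)cyclobut-2-en-1-one, via prenylketene (5-methylhexa-1,4-dien-1-one) 5 (not isolated)
Conditions: neat or concentrated in toluene, sealed tube, 120 °C
Reagents that add atoms: none
Why: Classical thermal self-condensation of a 1-ethoxyalkyne: retro-ene loss of ethene gives the aldoketene 5, which is trapped by unchanged 4 in a [2+2] cycloaddition with the nucleophilic β-carbon of the ynol ether bonding to the ketene carbonyl carbon; the single stereocentre (C4) is racemic and is destroyed in step 5.

**Step 3**
Reactants: 7 6-methoxy-1-benzofuran; 6 rac-3-ethoxy-2,4-bis(3-methylbut-2-en-1-yl)cyclobut-2-en-1-one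
Product: 10 rac-3-(6-methoxy-1-benzofuran-2-yl)-2,4-bis(3-methylbut-2-en-1-yl)cyclobut-2-en-1-one, via (6-methoxy-1-benzofuran-2-yl)lithium 8 (not isolated), via 3-ethoxy-1-(6-methoxy-1-benzofuran-2-yl)-2,4-bis(3-methylbut-2-en-1-yl)cyclobut-2-en-1-ol 9 (not isolated)
Conditions: n-BuLi, THF, −78 °C; then 6, −78 °C; then 1 M HCl, 0 °C → rt
Reagents that add atoms: water (O)
Why: C2-lithiation of the benzofuran, 1,2-addition to the vinylogous ester carbonyl, then acid-promoted loss of the tertiary hydroxyl and hydrolysis of the resulting alkoxy-stabilised cation (1,3-carbonyl transposition with loss of ethanol), the standard conversion of 3-alkoxycyclobutenones into 3-substituted cyclobutenones; the new carbonyl oxygen is delivered by water.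

**Step 4**
Reactants: 11 2-chloro-1,1-dimethoxyethane (chloroacetaldehyde dimethyl acetal)
Product: 13 methoxyethyne (methoxyacetylene), via sodium methoxyacetylide 12 (not isolated)
Conditions: NaNH2 (3 equiv), liq. NH3, −33 °C; then cold brine, distilled into cold toluene
Reagents that add atoms: none
Why: Classical alkoxyacetylene synthesis: amide-induced elimination of methanol and of HCl gives the acetylide, which is protonated on aqueous work-up; the volatile product is used as a stock solution.

**Step 5**
Reactants: 10 rac-3-(6-methoxy-1-benzofuran-2-yl)-2,4-bis(3-methylbut-2-en-1-yl)cyclobut-2-en-1-one; 13 methoxyethyne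
Product: 18 5-methoxy-3-(6-methoxy-1-benzofuran-2-yl)-2,4-bis(3-methylbut-2-en-1-yl)phenol, via vinylketene 3-(6-methoxy-1-benzofuran-2-yl)-7-methyl-2-(3-methylbut-2-en-1-yl)octa-1,3,6-trien-1-one 14 (not isolated), via rac-3-methoxy-4-[1-(6-methoxy-1-benzofuran-2-yl)-5-methylhexa-1,4-dien-1-yl]-4-(3-methylbut-2-en-1-yl)cyclobut-2-en-1-one 15 (not isolated), via dienylketene 3-methoxy-5-(6-methoxy-1-benzofuran-2-yl)-9-methyl-4-(3-methylbut-2-en-1-yl)deca-1,3,5,8-tetraen-1-one 16 (not isolated), via rac-3-methoxy-5-(6-methoxy-1-benzofuran-2-yl)-4,6-bis(3-methylbut-2-en-1-yl)cyclohexa-2,4-dien-1-one 17 (not isolated)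
Conditions: 13 (3 equiv), toluene, sealed tube, 80 → 110 °C
Reagents that add atoms: none
Why: Heating opens the strained cyclobutenone 10 by 4π-electrocyclic cleavage of C1–C4 (the C4 prenyl rotating outward) to vinylketene 14, and the polarised ynol ether 13 adds across the ketene C=C in a [2+2] cycloaddition, its CH carbon bonding to the ketene carbonyl carbon and its C–OMe carbon to the ketene α-carbon, to give 15. A second, reversible 4π opening gives dienylketene 16, which closes the six-membered carbocycle by thermal disrotatory 6π-electrocyclisation (ketene carbon to the prenyl-bearing diene terminus) to cyclohexadienone 17, and tautomerisation aromatises it to 18. The closest known reaction is the Danheiser benzannulation of cyclobutenones with alkoxyacetylenes, which gives 3-alkoxyphenols with exactly this relationship of substituents. Net, the two alkyne carbons are inserted between C1 and C2 of the four-membered ring, which forms the C8–C8a and C6–C7 bonds of the target and the whole pentasubstituted benzene ring in one operation, driven by release of ring strain and by aromatisation. No stereocentre is created, and the racemic centres of 10, 15 and 17 vanish on aromatisation. The regiochemistry needed (CH between the two oxygens, methoxy meta to the new hydroxyl, free hydroxyl beside the prenyl that came from C4) is fixed by the polarity match of ketene and ynol ether and by the connectivity of 10; because 10 carries the same group on C2 and C4, a shift of its ring double bond is degenerate. Chemoselectivity rests on the ynol ether being a far better ketenophile than the prenyl alkenes or the benzofuran C2=C3 bond; 13 has no β-hydrogen and so cannot fragment by retro-ene at this temperature, and a wrong-way opening of 15 is corrected because that opening is reversible.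

**Step 6**
Reactants: 18 5-methoxy-3-(6-methoxy-1-benzofuran-2-yl)-2,4-bis(3-methylbut-2-en-1-yl)phenol
Product: 21 7-methoxy-5-(6-methoxy-1-benzofuran-2-yl)-2,2-dimethyl-6-(3-methylbut-2-en-1-yl)-2H-chromene, via rac-7-methoxy-5-(6-methoxy-1-benzofuran-2-yl)-2,2-dimethyl-6-(3-methylbut-2-en-1-yl)-3-(phenylselanyl)-3,4-dihydro-2H-chromene 19 (not isolated), via the corresponding selenoxide 20 (not isolated)
Conditions: PhSeCl (1.05 equiv), CH2Cl2, −78 °C; then mCPBA (1.0 equiv), −78 °C; then i-Pr2NH, −78 °C → rt
Reagents that add atoms: none
Why: Phenol-assisted 6-endo selenoetherification (the seleniranium ion opens at its tertiary carbon), oxidation to the selenoxide and syn-elimination towards the only β-hydrogens (benzylic C4–H) give the 2H-chromene, a known route from ortho-prenylphenols to 2,2-dimethylchromenes. Only the prenyl beside the free hydroxyl can be trapped, since the other is flanked by the methoxy group, and low-temperature peracid with an amine scavenger spares the remaining alkene.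

**Step 7**
Reactants: 21 7-methoxy-5-(6-methoxy-1-benzofuran-2-yl)-2,2-dimethyl-6-(3-methylbut-2-en-1-yl)-2H-chromene
Product: 22 cathafuran C, 5-(6-hydroxy-1-benzofuran-2-yl)-2,2-dimethyl-6-(3-methylbut-2-en-1-yl)-2H-chromen-7-ol
Conditions: NaSEt (excess), DMF, 130 °C; then cold 1 M HCl to pH 5
Reagents that add atoms: none
Why: SN2 O-demethylation of both aryl methyl ethers by thiolate; the tertiary pyran ether cannot react by SN2, and the alkenes and benzofuran are inert to the nucleophile, as in known thiolate demethylations of methoxy-2,2-dimethylchromenes.

## Compound list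

1 | ethoxyethyne | C#COCC | starting material
2 | 1-bromo-3-methylbut-2-ene | CC(C)=CCBr | starting material
3 | lithium ethoxyacetylide | [Li]C#COCC | intermediate, not isolated
4 | 1-ethoxy-5-methylhex-4-en-1-yne | CCOC#CCC=C(C)C | intermediate
5 | 5-methylhexa-1,4-dien-1-one (prenylketene) | CC(C)=CCC=C=O | intermediate, not isolated
6 | rac-3-ethoxy-2,4-bis(3-methylbut-2-en-1-yl)cyclobut-2-en-1-one | CCOC1=C(CC=C(C)C)C(=O)C1CC=C(C)C | intermediate
7 | 6-methoxy-1-benzofuran | COc1ccc2ccoc2c1 | starting material
8 | (6-methoxy-1-benzofuran-2-yl)lithium | [Li]c1cc2ccc(OC)cc2o1 | intermediate, not isolated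
9 | 3-ethoxy-1-(6-methoxy-1-benzofuran-2-yl)-2,4-bis(3-methylbut-2-en-1-yl)cyclobut-2-en-1-ol (racemic, mixture of diastereomers) | CCOC1=C(CC=C(C)C)C(O)(c2cc3ccc(OC)cc3o2)C1CC=C(C)C | intermediate, not isolated
10 | rac-3-(6-methoxy-1-benzofuran-2-yl)-2,4-bis(3-methylbut-2-en-1-yl)cyclobut-2-en-1-one | O=C1C(CC=C(C)C)=C(c2cc3ccc(OC)cc3o2)C1CC=C(C)C | intermediate
11 | 2-chloro-1,1-dimethoxyethane | COC(CCl)OC | starting material
12 | sodium methoxyacetylide | [Na+].[C-]#COC | intermediate, not isolated
13 | methoxyethyne | C#COC | intermediate
14 | 3-(6-methoxy-1-benzofuran-2-yl)-7-methyl-2-(3-methylbut-2-en-1-yl)octa-1,3,6-trien-1-one (C4 alkyl trans to the ketene carbon) | O=C=C(CC=C(C)C)/C(c1cc2ccc(OC)cc2o1)=C/CC=C(C)C | intermediate, not isolated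
15 | rac-3-methoxy-4-[1-(6-methoxy-1-benzofuran-2-yl)-5-methylhexa-1,4-dien-1-yl]-4-(3-methylbut-2-en-1-yl)cyclobut-2-en-1-one | O=C1C=C(OC)C1(CC=C(C)C)/C(c1cc2ccc(OC)cc2o1)=C/CC=C(C)C | intermediate, not isolated
16 | 3-methoxy-5-(6-methoxy-1-benzofuran-2-yl)-9-methyl-4-(3-methylbut-2-en-1-yl)deca-1,3,5,8-tetraen-1-one (ketene arm cis to the dienyl arm) | O=C=C/C(OC)=C(/CC=C(C)C)\C(c1cc2ccc(OC)cc2o1)=C\CC=C(C)C | intermediate, not isolated
17 | rac-3-methoxy-5-(6-methoxy-1-benzofuran-2-yl)-4,6-bis(3-methylbut-2-en-1-yl)cyclohexa-2,4-dien-1-one | O=C1C=C(OC)C(CC=C(C)C)=C(c2cc3ccc(OC)cc3o2)C1CC=C(C)C | intermediate, not isolated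
18 | 5-methoxy-3-(6-methoxy-1-benzofuran-2-yl)-2,4-bis(3-methylbut-2-en-1-yl)phenol | Oc1cc(OC)c(CC=C(C)C)c(-c2cc3ccc(OC)cc3o2)c1CC=C(C)C | intermediate
19 | rac-7-methoxy-5-(6-methoxy-1-benzofuran-2-yl)-2,2-dimethyl-6-(3-methylbut-2-en-1-yl)-3-(phenylselanyl)-3,4-dihydro-2H-chromene | COc1cc2c(c(-c3cc4ccc(OC)cc4o3)c1CC=C(C)C)CC([Se]c1ccccc1)C(C)(C)O2 | intermediate, not isolated
20 | selenoxide of 19 (mixture of diastereomers at selenium) | COc1cc2c(c(-c3cc4ccc(OC)cc4o3)c1CC=C(C)C)CC([Se](=O)c1ccccc1)C(C)(C)O2 | intermediate, not isolated
21 | 7-methoxy-5-(6-methoxy-1-benzofuran-2-yl)-2,2-dimethyl-6-(3-methylbut-2-en-1-yl)-2H-chromene | COc1cc2c(c(-c3cc4ccc(OC)cc4o3)c1CC=C(C)C)C=CC(C)(C)O2 | intermediate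
22 | cathafuran C, 5-(6-hydroxy-1-benzofuran-2-yl)-2,2-dimethyl-6-(3-methylbut-2-en-1-yl)-2H-chromen-7-ol | CC(C)=CCc1c(O)cc2c(c1-c1cc3ccc(O)cc3o1)C=CC(C)(C)O2 | target

## Step count and least certain steps

Total: 7 steps. Longest linear sequence: 6 steps (1, 2, 3, 5, 6, 7); step 4 is a one-step side branch.

**Step 5 (key step).** The vinylketene may be consumed by self-condensation or by acylating the product phenol before methoxyethyne captures it. The ring opening of 15 may also favour the geometry that cannot close, so that the sequence stalls. Both are aggravated by the bulky 2-benzofuranyl group flanked by two prenyl groups. The fallback builds the benzofuran after the arene, so that only a rod-like alkynyl group is carried through the benzannulation. It sets out from 6. Addition of lithium (trimethylsilyl)acetylide and the same acidic transposition as in step 3 should give rac-2,4-bis(3-methylbut-2-en-1-yl)-3-[(trimethylsilyl)ethynyl]cyclobut-2-en-1-one F1. Heating F1 with 13 should give 5-methoxy-2,4-bis(3-methylbut-2-en-1-yl)-3-[(trimethylsilyl)ethynyl]phenol F2. Desilylation with K2CO3 in methanol should give 3-ethynyl-5-methoxy-2,4-bis(3-methylbut-2-en-1-yl)phenol F3. A Sonogashira coupling of F3 with commercial 2-iodo-5-methoxyphenol (Pd/Cu, Et3N, DMF, warm), with 5-endo cycloisomerisation of the ortho-alkynylphenol in the same flask, comes back to the route at 18.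

**Step 2.** The ketene may dimerise or be diverted, or product 6 may react further with the ynol ether at 120 °C, so that the self-condensation gives little cyclobutenone. The fallback makes the ketene by a different process at room temperature. It sets out from 4. Commercial 5-methylhex-4-enoic acid is converted with oxalyl chloride into 5-methylhex-4-enoyl chloride F4. Slow addition of F4 to 4 and triethylamine in dichloromethane generates ketene 5 by dehydrochlorination, and the crossed [2+2] cycloaddition comes back to the route at 6.

**Step 6.** Electrophilic selenium may attack the second prenyl alkene, the nucleophilic ring position between the two oxygens, or benzofuran C3 instead of closing the pyran, and the oxidation may touch the remaining alkene. The fallback is a one-step oxidative closure by a different mechanism. It sets out from 18. DDQ in benzene at room temperature abstracts hydride from the benzylic position ortho to the free hydroxyl to give the ortho-quinone methide 3-methoxy-5-(6-methoxy-1-benzofuran-2-yl)-4-(3-methylbut-2-en-1-yl)-6-(3-methylbut-2-en-1-ylidene)cyclohexa-2,4-dien-1-one F5, which closes by oxa-6π-electrocyclisation and comes back to the route at 21. It is not the first choice because the other prenyl group is para to the same hydroxyl and may compete for the oxidant.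

**Step 7.** The second methyl ether may be cleaved only sluggishly, or hot thiolate and base may open the chromene or shift the prenyl double bond. The fallback moves the demethylation ahead of the pyran closure. It sets out from 18. NaSEt in DMF should give 5-(6-hydroxy-1-benzofuran-2-yl)-4,6-bis(3-methylbut-2-en-1-yl)benzene-1,3-diol F6, in which the two hydroxyl/prenyl pairs are equivalent. One equivalent of PhSeCl should then give 5-(6-hydroxy-1-benzofuran-2-yl)-2,2-dimethyl-6-(3-methylbut-2-en-1-yl)-3-(phenylselanyl)-3,4-dihydro-2H-chromen-7-ol F7, whichever pair reacts. Oxidation to its selenoxide F8 and syn-elimination come back to the route at 22. Over-cyclisation to the bis-pyran is limited by the stoichiometry.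

## Further compounds

F1 | step 5 | rac-2,4-bis(3-methylbut-2-en-1-yl)-3-[(trimethylsilyl)ethynyl]cyclobut-2-en-1-one | O=C1C(CC=C(C)C)=C(C#C[Si](C)(C)C)C1CC=C(C)C
F2 | step 5 | 5-methoxy-2,4-bis(3-methylbut-2-en-1-yl)-3-[(trimethylsilyl)ethynyl]phenol | Oc1cc(OC)c(CC=C(C)C)c(C#C[Si](C)(C)C)c1CC=C(C)C
F3 | step 5 | 3-ethynyl-5-methoxy-2,4-bis(3-methylbut-2-en-1-yl)phenol | Oc1cc(OC)c(CC=C(C)C)c(C#C)c1CC=C(C)C
F4 | step 2 | 5-methylhex-4-enoyl chloride | CC(C)=CCCC(Cl)=O
F5 | step 6 | 3-methoxy-5-(6-methoxy-1-benzofuran-2-yl)-4-(3-methylbut-2-en-1-yl)-6-(3-methylbut-2-en-1-ylidene)cyclohexa-2,4-dien-1-one | O=C1C=C(OC)C(CC=C(C)C)=C(c2cc3ccc(OC)cc3o2)C1=CC=C(C)C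
F6 | step 7 | 5-(6-hydroxy-1-benzofuran-2-yl)-4,6-bis(3-methylbut-2-en-1-yl)benzene-1,3-diol | Oc1ccc2cc(-c3c(CC=C(C)C)c(O)cc(O)c3CC=C(C)C)oc2c1
F7 | step 7 | rac-5-(6-hydroxy-1-benzofuran-2-yl)-2,2-dimethyl-6-(3-methylbut-2-en-1-yl)-3-(phenylselanyl)-3,4-dihydro-2H-chromen-7-ol | CC(C)=CCc1c(O)cc2c(c1-c1cc3ccc(O)cc3o1)CC([Se]c1ccccc1)C(C)(C)O2
F8 | step 7 | selenoxide of F7 | CC(C)=CCc1c(O)cc2c(c1-c1cc3ccc(O)cc3o1)CC([Se](=O)c1ccccc1)C(C)(C)O2
A1 | alternative 1 | 2-(3,5-dimethoxyphenyl)-6-methoxy-1-benzofuran | COc1cc(OC)cc(-c2cc3ccc(OC)cc3o2)c1
A2 | alternative 1 | 5-(6-hydroxy-1-benzofuran-2-yl)benzene-1,3-diol (moracin M) | Oc1cc(O)cc(-c2cc3ccc(O)cc3o2)c1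
A3 | alternative 2 | 5-bromo-7-methoxy-2,2-dimethyl-6-(3-methylbut-2-en-1-yl)-2H-chromene | COc1cc2OC(C)(C)C=Cc2c(Br)c1CC=C(C)C
A4 | alternative 3 | 5-(6-methoxy-1-benzofuran-2-yl)cyclohexane-1,3-dione | O=C1CC(=O)CC(c2cc3ccc(OC)cc3o2)C1
A5 | alternative 3 | 3-ethoxy-5-(6-methoxy-1-benzofuran-2-yl)-6-(3-methylbut-2-en-1-yl)cyclohex-2-en-1-one | CCOC1=CC(=O)C(CC=C(C)C)C(c2cc3ccc(OC)cc3o2)C1
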